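Numbering: ring A is the quinone ring C1(=O)–C2(OMe)=C3H–C4(=O), ring B is C4a–C8a with OMe at C6 and the aryl group at C8, and ring C is the veratryl group. The retrosynthesis first goes from quinone to 1,4-diol, then cuts ring A at C1–C8a (the ring-closing bond) and at C4–C4a, and last cuts the C8–C1' biaryl bond.
Enabling feature: C4a and C8a are neighbouring carbons of ring B that both carry acyl carbons, and C8a is wedged between C4a and the aryl-bearing C8. Acylation at C8a would pair two acceptor carbons, whereas an aryne C4a≡C8a takes up both carbons in one operation, and the C8 aryl group beside it decides which end receives the nucleophile.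
The four-carbon partner is 3-methoxyfuran-2(5H)-one. Its ring oxygen sits on the future C4, so as the furanolate this future carbonyl carbon is a donor (polarity reversal). Its lactone carbonyl, next to C–OMe, is the acyl acceptor that becomes C1.
Forward order: rings B and C are joined first (Suzuki–Miyaura at C–I, with C–Br kept as the aryne trigger). The butenolide is made in three steps from α-hydroxy-γ-butyrolactone, the annulation closes ring A, and Ag2O sets the quinone level.
Stereochemistry: the target has no stereocentre and no hindered axis. The racemic or transient centres on the way are all erased.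

Key step: step 5

Remark: the C8–C1' axis has no ortho substituent on ring C and is taken as freely rotating. 4-Bromo-3-iodoanisole, the boronic acid and α-hydroxy-γ-butyrolactone are taken as catalogue chemicals.

Step 1
Reactants: 1 1-bromo-2-iodo-4-methoxybenzene (4-bromo-3-iodoanisole); 2 (3,4-dimethoxyphenyl)boronic acid
Product: 3 2-bromo-3',4',5-trimethoxy-1,1'-biphenyl
Conditions: Pd(PPh3)4 (cat.), Na2CO3, DME/H2O, 80 °C, 1.0 equiv of 2
Reagents that add atoms: none
Why: In this Suzuki–Miyaura coupling, zerovalent palladium inserts into C–I much faster than into C–Br, so one equivalent of 2 should couple at the iodide only and leave the bromide as the later aryne trigger.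

Step 2
Reactants: 4 (±)-3-hydroxydihydrofuran-2(3H)-one (α-hydroxy-γ-butyrolactone)
Product: 5 (±)-3-methoxydihydrofuran-2(3H)-one
Conditions: MeI, Ag2O, MeCN, rt, dark
Reagents that add atoms: iodomethane, CI
Why: Purdie O-methylation alkylates the secondary alcohol under nearly neutral conditions, so the lactone should neither open nor eliminate, and the racemic centre is erased in step 4.

Step 3
Reactants: 5 (±)-3-methoxydihydrofuran-2(3H)-one
Product: 7 (±)-3-methoxy-3-(phenylselanyl)dihydrofuran-2(3H)-one, via lithium enolate 6 (not isolated)
Conditions: LiN(iPr)2, THF, −78 °C; PhSeBr, −78 °C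
Reagents that add atoms: benzeneselenenyl bromide, Br[Se]c1ccccc1
Why: Kinetic enolate formation and electrophilic α-selenenylation of a lactone place PhSe at C3; the enolate has no β-leaving group, and the new quaternary centre is racemic and short-lived.

Step 4
Reactants: 7 (±)-3-methoxy-3-(phenylselanyl)dihydrofuran-2(3H)-one
Product: 9 3-methoxyfuran-2(5H)-one, via selenoxide 8 (not isolated)
Conditions: 30% aq H2O2, pyridine, CH2Cl2, 0 °C → rt
Reagents that add atoms: none
Why: In this selenoxide syn-elimination the only β-hydrogens sit at C4, so the C3=C4 enol-ether double bond should form unambiguously at or below room temperature.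

Step 5
Reactants: 9 3-methoxyfuran-2(5H)-one; 3 2-bromo-3',4',5-trimethoxy-1,1'-biphenyl
Product: 15 8-(3,4-dimethoxyphenyl)-2,6-dimethoxynaphthalene-1,4-diol, via lithium furanolate 10 (not isolated), via aryne 11 (not isolated), via aryllithium 12 (not isolated), via bridged alkoxide 13 (not isolated), via dilithium diolate 14 (not isolated)
Conditions: lithium 2,2,6,6-tetramethylpiperidide (5 equiv, from the amine and n-BuLi), THF, −78 °C; 9 (2 equiv), −78 °C; 3 (1 equiv), −78 °C → rt; AcOH quench, under Ar
Reagents that add atoms: none
Why: Proposed new method: the lithium amide turns 9 into the aromatic furanolate 10 and removes the only hydrogen ortho to bromine in 3 (C4a–H), so loss of LiBr gives aryne 11 with its triple bond fixed at C4a≡C8a; C5 of 10 (the future C4) adds to C4a, and the aryllithium 12 thus formed at C8a attacks the lactone carbonyl (the future C1), which makes the C1–C8a bond and closes ring A. The closest known reaction type is the annulation of phthalide and 3-cyanophthalide anions with arynes made from haloarenes and lithium amides (Hauser–Kraus type, giving anthraquinones), together with the [4+2] addition of arynes to 2-alkoxyfurans; the new element is the monocyclic butenolide donor. The six-membered carbocycle closes by a 6-exo-trig acyl addition to give the 1,4-epoxy-bridged alkoxide 13, whose hemiketal bridge opens at C1–O and whose C4–H is then removed by base, so ring A aromatises to diolate 14, which AcOH protonates to 15. No lasting stereocentre is made, because the transient centres at C1 and C4 vanish on aromatisation. The required orientation (donor carbon to C4a, carbanion at C8a) is secured by the C8 aryl group beside the triple bond, which is sigma-withdrawing and bulky and so leaves C4a the more open and more electrophilic terminus, the same sense as the second addition in the Hart m-terphenyl synthesis, while the C6 methoxy group, meta and para to the aryne carbons, should exert little bias. Attack through C5 rather than C3 of 10 is expected because C3 carries the methoxy group and would give a quaternary centre with no path to an aromatic product.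

Step 6
Reactants: 15 8-(3,4-dimethoxyphenyl)-2,6-dimethoxynaphthalene-1,4-diol
Product: 16 8-(3,4-dimethoxyphenyl)-2,6-dimethoxynaphthalene-1,4-dione (target)
Conditions: Ag2O, Na2SO4, CH2Cl2, rt
Reagents that add atoms: none
Why: Two-electron oxidation of a 1,4-hydroquinone to the quinone by Ag2O is fast and mild, and the aryl methyl ethers of rings B and C oxidise only at much higher potential.

Compound list
1 | 1-bromo-2-iodo-4-methoxybenzene | COc1ccc(Br)c(I)c1 | starting material
2 | (3,4-dimethoxyphenyl)boronic acid | COc1ccc(B(O)O)cc1OC | starting material
3 | 2-bromo-3',4',5-trimethoxy-1,1'-biphenyl | COc1ccc(Br)c(-c2ccc(OC)c(OC)c2)c1 | intermediate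
4 | (±)-3-hydroxydihydrofuran-2(3H)-one | OC1CCOC1=O | starting material
5 | (±)-3-methoxydihydrofuran-2(3H)-one | COC1CCOC1=O | intermediate
6 | lithium enolate of 5 (lithium 3-methoxy-4,5-dihydrofuran-2-olate) | [Li+].COC1=C([O-])OCC1 | intermediate
7 | (±)-3-methoxy-3-(phenylselanyl)dihydrofuran-2(3H)-one | COC1(CCOC1=O)[Se]c1ccccc1 | intermediate
8 | 3-methoxy-3-(phenylseleninyl)dihydrofuran-2(3H)-one (selenoxide, racemic, mixture at Se) | COC1(CCOC1=O)[Se](=O)c1ccccc1 | intermediate
9 | 3-methoxyfuran-2(5H)-one | COC1=CCOC1=O | intermediate
10 | lithium 3-methoxyfuran-2-olate | [Li+].[O-]c1occc1OC | intermediate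
11 | 3-(3,4-dimethoxyphenyl)-5-methoxy-1,2-didehydrobenzene (aryne) | COC1=CC#CC(c2ccc(OC)c(OC)c2)=C1 | intermediate
12 | 5-[3-(3,4-dimethoxyphenyl)-2-lithio-5-methoxyphenyl]-3-methoxyfuran-2(5H)-one (racemic) | COC1=CC(OC1=O)c1cc(OC)cc(-c2ccc(OC)c(OC)c2)c1[Li] | intermediate
13 | lithium 8-(3,4-dimethoxyphenyl)-2,6-dimethoxy-1,4-dihydro-1,4-epoxynaphthalen-1-olate (racemic) | [Li]OC12OC(C=C1OC)c1cc(OC)cc(-c3ccc(OC)c(OC)c3)c12 | intermediate
14 | dilithium 8-(3,4-dimethoxyphenyl)-2,6-dimethoxynaphthalene-1,4-diolate | COc1cc(O[Li])c2cc(OC)cc(-c3ccc(OC)c(OC)c3)c2c1O[Li] | intermediate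
15 | 8-(3,4-dimethoxyphenyl)-2,6-dimethoxynaphthalene-1,4-diol | COc1cc(O)c2cc(OC)cc(-c3ccc(OC)c(OC)c3)c2c1O | intermediate
16 | 8-(3,4-dimethoxyphenyl)-2,6-dimethoxynaphthalene-1,4-dione | COC1=CC(=O)c2cc(OC)cc(-c3ccc(OC)c(OC)c3)c2C1=O | target

Total steps: 6. Longest linear sequence: 5 (steps 2, 3, 4, 5, 6).

Steps most likely to fail

Step 5. Several processes could compete with the intended annulation:
- The furanolate may add through C3 instead of C5.
- The furanolate may decay before the aryne is released.
- The free amine may capture the aryne.
- The orientation of addition to the aryne may be poorly controlled.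

The fallback uses known chemistry, sets out from 3 and comes back at 15.
- Commercial dimethyl squarate is reduced with LiAlH(OtBu)3 in THF at low temperature to 4-hydroxy-2,3-dimethoxycyclobut-2-en-1-one F1.
- Aqueous HCl converts this, with loss of methanol, into 3-methoxycyclobut-3-ene-1,2-dione F2.
- Bromine–lithium exchange on 3 (n-BuLi, THF, −78 °C) gives 2-lithio-3',4',5-trimethoxybiphenyl F3.
- This adds to the ketone-like carbonyl of the dione, the one next to C–OMe (the other is a vinylogous ester). The product is 4-hydroxy-3-methoxy-4-(3',4',5-trimethoxybiphenyl-2-yl)cyclobut-2-en-1-one F4.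
- Heating in xylene (Moore–Liebeskind ring expansion) opens the four-membered ring to the (Z)-vinylketene F5.
- The ketene closes on the only free ortho carbon of ring B and tautomerises to 15, with the methoxy group again next to the carbon bound to C8a.

Step 3. Enolisation may be incomplete, the lactone may undergo Claisen self-condensation, or the selenium group may be lost by ionisation at the O,Se-substituted carbon. The fallback sets out from 4 and comes back at 9, bypassing steps 2 to 4. The alcohol is oxidised with Dess–Martin periodinane in CH2Cl2 to the 2,3-dione, which rests as its enol 3-hydroxyfuran-2(5H)-one F6. The enol oxygen is then methylated with Me3SiCHN2 in toluene/MeOH. In this way the enol-ether level is reached by alcohol oxidation instead of enolate dehydrogenation.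

Step 1. The preference for iodide over bromide may erode, which would lead to double arylation or to hydrodebromination. The fallback sets out from 2 and comes back at 3.
- Suzuki–Miyaura coupling of 2 with commercial 2-bromo-4-methoxyaniline, which has a single halogen, gives 3',4',5-trimethoxybiphenyl-2-amine F7.
- Diazotisation (NaNO2, aq HBr, 0 °C) gives 3',4',5-trimethoxybiphenyl-2-diazonium bromide F8.
- CuBr (Sandmeyer reaction) then installs the bromine at the position of the former amino group.

Further compounds
F1 | step 5 | 4-hydroxy-2,3-dimethoxycyclobut-2-en-1-one (racemic) | COC1=C(OC)C(O)C1=O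
F2 | step 5 | 3-methoxycyclobut-3-ene-1,2-dione | COC1=CC(=O)C1=O
F3 | step 5 | 2-lithio-3',4',5-trimethoxybiphenyl | COc1ccc([Li])c(-c2ccc(OC)c(OC)c2)c1
F4 | step 5 | 4-hydroxy-3-methoxy-4-(3',4',5-trimethoxybiphenyl-2-yl)cyclobut-2-en-1-one (racemic) | COC1=CC(=O)C1(O)c1ccc(OC)cc1-c1ccc(OC)c(OC)c1
F5 | step 5 | (Z)-4-hydroxy-3-methoxy-4-(3',4',5-trimethoxybiphenyl-2-yl)buta-1,3-dien-1-one (vinylketene) | O=C=C/C(OC)=C(O)\c1ccc(OC)cc1-c1ccc(OC)c(OC)c1
F6 | step 3 | 3-hydroxyfuran-2(5H)-one | OC1=CCOC1=O
F7 | step 1 | 3',4',5-trimethoxybiphenyl-2-amine | COc1ccc(N)c(-c2ccc(OC)c(OC)c2)c1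
F8 | step 1 | 3',4',5-trimethoxybiphenyl-2-diazonium bromide | COc1ccc([N+]#N)c(-c2ccc(OC)c(OC)c2)c1.[Br-]
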